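## Analysis of the target

The target is a macrocyclic bis(bibenzyl): four benzene rings held in a 19-membered ring by two diaryl ether oxygens and two CH2CH2 bridges. Ring A is a phenol with the ring B oxygen ortho to its OH and a bridge para to it. Ring B is a meta-phenylene carrying that oxygen and the second bridge. Ring C is 1,2,3-trioxygenated: a catechol, then the ring D oxygen, with the bridge to ring B meta to that oxygen. Ring D is a para-phenylene between the ring C oxygen and the bridge to ring A. There are no stereocentres, and the ring is large enough that no configurationally stable planar chirality is expected, so only constitution has to be controlled. The sensitive groups are the three phenols, above all the oxidation-prone catechol of ring C; they are best carried as methyl ethers and freed together at the end. The hard parts are closing the 19-membered ring and making the ring C–O–ring D ether, because the ring C oxygen is flanked by another oxygen substituent and ring D has no group that activates it for substitution. The strategy rests on ring D: its six carbons carry only the ether oxygen and, para to it, the bridge, so four of them can come from C3–C6 of a 4-aryloxy-2-pyrone and two from an alkyne. With pyrone and alkyne at the two ends of an open chain, forming ring D also closes the macrocycle.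

## Retrosynthetic reasoning

**21 to 20.** The three phenolic O–H bonds are traced back to O–CH3. Methyl ethers survive every earlier operation, and one Lewis-acid demethylation at the end frees the catechol only when nothing oxidising follows. Diaryl ethers are not cleaved under those conditions.

**20 to 18 (through 19).** The CH2 of the ring D–ring A bridge that sits on ring D is traced back to C=O. This carbonyl is not a detour: it is the group that will activate the alkyne in the ring-forming step. Because it ends up benzylic and para to an aryloxy group, it can be removed by silane/acid ionic hydrogenation through alcohol 19.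

**18 to 16 (through 17).** Two ring D bonds are cut: the bond between the carbon ortho to the ether oxygen and its meta neighbour, and the bond between the acyl-bearing carbon and the other meta carbon. A CO–O bridge is added back across the ring. This opens ring D and the macrocycle in one operation and gives the seco compound 16, a 4-aryloxy-2-pyrone at one chain end and an ethynyl ketone at the other. The cut is made here because ring D is the only ring with no substituent pattern to protect, and because forming it de novo avoids any substitution on an unactivated para-phenylene. The forward reaction must bond pyrone C3 to the terminal alkyne carbon and pyrone C6 to the acyl-bearing carbon, then lose the bridge by decarboxylative cycloreversion.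

**16 to 15.** The ynone is traced back to the secondary propargylic alcohol 15, to be oxidised as the last operation before the cycloaddition. The pyrone is an electrophile that would not survive organomagnesium, hydride, amine or hydroxide reagents, and a ynone would not survive the phenoxide needed to attach the pyrone. The alkynyl carbinol is therefore built first, the pyrone attached second, and the ynone unmasked third under neutral conditions.

**15 to 12 and 14.** The pyrone C4–O bond is cut. Tosylate 14, made from hydroxypyrone 13, is a vinylogous acyl sulfonate, so the hindered ring C phenoxide of 12 can displace it by addition–elimination at room temperature. This replaces a copper coupling on a crowded, electron-rich phenol.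

**12 to 11 to 10.** The bond between the carbinol carbon and the alkyne is cut, giving arylacetaldehyde 11 and an ethynyl-metal nucleophile. Aldehyde 11 is one hydride reduction away from methyl ester 10, so the ring A side chain is carried as a robust ester for as long as possible.

**10 to 8 (through 9).** The saturated ring B–ring C bridge and the free ring C phenol are traced back to stilbene 8 with a benzyl ether. One hydrogenation saturates the alkene and removes the benzyl group, so the protecting group costs no separate step.

**8 to 7 and 2.** The ring B carbon–oxygen bond is cut. The phenol is native to ester 2 (from acid 1), and the bromide sits on ring B of stilbene 7, which has no enolisable or electrophilic group. A ligand-accelerated Ullmann coupling has to join them.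

**7 to 4 and 6.** The stilbene double bond is cut by a Wittig disconnection. Ring C already carries an aldehyde in 3, which needs only benzylation to 4. Ring B carries a benzylic bromide in 5, which gives phosphonium salt 6 in one step. Neither partner needs a change of oxidation level.

## Alternatives that were turned down

**Alternative 1:** The ring C–O–ring D bond is cut, giving the seco bis-phenol A1, in which ring C is a 2,6-dibromophenol and ring D a 2,6-dichlorophenol. Forward, anodic oxidation of A1 and reduction in the same pot would bond the ring D phenol oxygen to a bromine-bearing ortho carbon of ring C and close the ring as A2.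
- For: this phenol-coupling mode runs at room temperature and is established for macrocyclic diaryl ethers with an ortho oxygen. It makes the most hindered ether of the target directly, with the ring C hydroxyl already in place. On that bond it is stronger than any copper coupling.
- Against: four halogens must be put on and three taken off. In A2 the remaining bromine must be exchanged for oxygen before the two chlorines are hydrogenolysed, since C–Br is lost first under reducing conditions, and that exchange takes place next to two oxygen substituents. A1 also needs both bridges and the ring A–ring B ether in place with two free phenols of different oxidation potential. Electrolysis at high dilution moves little material.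
- Comparison: the chosen route delivers ring D bare and every oxygen in its final position, and needs two steps after ring closure where A2 needs about four.

**Alternative 2:** The ring A carbon–oxygen bond is cut, giving the seco phenol A3 with a fluoride ortho to a nitro group on ring A. Forward, a carbonate or fluoride base at high dilution would let the ring B phenoxide displace fluoride and close the ring as A4.
- For: nitro-activated SNAr is probably the most dependable way to close a macrocyclic diaryl ether. It is mild, fast and tolerant of moderate dilution. On certainty of ring closure it is ahead of the chosen key step.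
- Against: the nitro group is not in the target. Turning it into the ring A hydroxyl takes reduction, diazotisation and hydrolysis on the macrocycle, and diazonium hydrolysis in an electron-rich poly(aryl ether) is prone to reduction and azo coupling. A3 also still needs the ring C–O–ring D ether, made earlier by copper coupling of a hindered phenol with an unactivated para-substituted halide, which is the weakest bond-forming step of that plan.
- Comparison: the chosen route gives up some certainty in ring closure. In return it makes the ring C–O–ring D link by a mild addition–elimination on a pyrone, needs no functional-group exchange on the macrocycle, and has a two-step end game.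

**Alternative 3:** A carbonyl is inserted into the ring B carbon–oxygen bond, giving the 20-membered aryl ester A5. Forward, zerovalent nickel with a chelating bis(dicyclohexylphosphino) ligand would insert into the acyl C–O bond, lose CO and reductively eliminate to the 19-membered ether A6, which is identical with 20.
- For: macrolactonisation to A5 is a reliable ring closure, and A6 is one demethylation from the target. The end game is shorter than in the chosen route by one step.
- Against: aryl–oxygen reductive elimination from nickel is the hardest elementary step of the cycle. Decarbonylative etherification is established mainly for esters whose acyl part is an azine, where nitrogen coordination assists. A5 is a plain benzoate with an electron-rich ortho-methoxy aryloxide, so ester cleavage or decarbonylation without C–O bond formation would be expected to compete at the high temperature needed. Ring contraction in a macrocycle adds a second unknown.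
- Comparison: both key steps are untried at this ring size. The chosen one consists of two pericyclic steps of known type that need only heat and whose regiochemistry can be argued from polarity, whereas A5 lies outside the demonstrated substrate range of its catalytic step.

Key step: step 12

## Assumptions

- Ring B is introduced as 3-bromobenzyl bromide (5), so that aldehyde 3 can serve, after benzylation, as the carbonyl partner of the Wittig reaction; 1, 3, 5 and 13 are taken to be commercially available.
- Stilbenes 7 and 8 are carried as E/Z mixtures because both isomers give the same bibenzyl. Compounds 12, 15, 17 and 19 are racemic and their stereocentres are removed later; SMILES without stereo-descriptors denote these mixtures.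

## Route

Step 1
Reactants: 1 3-hydroxy-4-methoxyphenylacetic acid
Product: 2 methyl (3-hydroxy-4-methoxyphenyl)acetate
Conditions: MeOH, H2SO4 (cat.), reflux
Reagents that add atoms: methanol, CO
Why: Fischer esterification; the phenol is untouched under acid catalysis, and the ester keeps the side chain at the oxidation level from which the aldehyde is reached later.

Step 2
Reactants: 3 3-hydroxy-4,5-dimethoxybenzaldehyde
Product: 4 3-(benzyloxy)-4,5-dimethoxybenzaldehyde
Conditions: BnBr, K2CO3, DMF, rt
Reagents that add atoms: benzyl bromide, BrCc1ccccc1
Why: Williamson etherification of the phenoxide; benzyl is chosen because it is removed in the same hydrogenation that saturates the bridge (step 6).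

Step 3
Reactants: 5 3-bromobenzyl bromide
Product: 6 (3-bromobenzyl)triphenylphosphonium bromide
Conditions: PPh3, toluene, reflux
Reagents that add atoms: triphenylphosphine, c1ccc(cc1)P(c1ccccc1)c1ccccc1
Why: SN2 quaternisation at the benzylic bromide; the aryl bromide is inert to the phosphine and the salt should precipitate from toluene.

Step 4
Reactants: 6 (3-bromobenzyl)triphenylphosphonium bromide, 4 3-(benzyloxy)-4,5-dimethoxybenzaldehyde
Product: 7 1-(benzyloxy)-5-[2-(3-bromophenyl)ethenyl]-2,3-dimethoxybenzene (E/Z mixture)
Conditions: t-BuOK, THF, 0 °C; then 4, 0 °C → rt
Reagents that add atoms: none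
Why: Wittig olefination with a semi-stabilised benzylic ylide; the aryl bromide and the benzyl ether are inert, and the E/Z ratio is irrelevant because the alkene is hydrogenated in step 6.

Step 5
Reactants: 7 1-(benzyloxy)-5-[2-(3-bromophenyl)ethenyl]-2,3-dimethoxybenzene (E/Z mixture), 2 methyl (3-hydroxy-4-methoxyphenyl)acetate
Product: 8 methyl [3-(3-{2-[3-(benzyloxy)-4,5-dimethoxyphenyl]ethenyl}phenoxy)-4-methoxyphenyl]acetate (E/Z mixture)
Conditions: CuI (10 mol %), N,N-dimethylglycine hydrochloride (30 mol %), Cs2CO3, 1,4-dioxane, 100 °C
Reagents that add atoms: none
Why: Ligand-accelerated Ullmann diaryl ether coupling on monovalent copper, which accepts unactivated aryl bromides and ortho-methoxy phenols; 7 has no enolisable or electrophilic group, and the methyl ester tolerates anhydrous carbonate.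

Step 6
Reactants: 8 methyl [3-(3-{2-[3-(benzyloxy)-4,5-dimethoxyphenyl]ethenyl}phenoxy)-4-methoxyphenyl]acetate (E/Z mixture)
Product: 10 methyl [3-(3-{2-[3-hydroxy-4,5-dimethoxyphenyl]ethyl}phenoxy)-4-methoxyphenyl]acetate, via bibenzyl benzyl ether 9 (not isolated)
Conditions: H2 (1 atm), 10% Pd/C, EtOAc–MeOH, rt
Reagents that add atoms: none
Why: Catalytic hydrogenation saturates the stilbene and hydrogenolyses the benzyl ether in one operation; the ester, the methyl ethers and the diaryl ether are inert.

Step 7
Reactants: 10 methyl [3-(3-{2-[3-hydroxy-4,5-dimethoxyphenyl]ethyl}phenoxy)-4-methoxyphenyl]acetate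
Product: 11 [3-(3-{2-[3-hydroxy-4,5-dimethoxyphenyl]ethyl}phenoxy)-4-methoxyphenyl]acetaldehyde
Conditions: i-Bu2AlH (2.2 equiv.), CH2Cl2, −78 °C; MeOH, then aq. potassium sodium tartrate
Reagents that add atoms: none
Why: Partial reduction of the ester; the first equivalent is consumed by the phenol, and the tetrahedral aluminium hemiacetal is stable at −78 °C and collapses to the aldehyde only on work-up. The aldehyde is used crude at once.

Step 8
Reactants: 11 [3-(3-{2-[3-hydroxy-4,5-dimethoxyphenyl]ethyl}phenoxy)-4-methoxyphenyl]acetaldehyde
Product: 12 rac-1-[3-(3-{2-[3-hydroxy-4,5-dimethoxyphenyl]ethyl}phenoxy)-4-methoxyphenyl]but-3-yn-2-ol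
Conditions: HC≡CMgBr (3 equiv.), THF, −78 → 0 °C; aq. NH4Cl
Reagents that add atoms: ethynylmagnesium bromide, C#C[Mg]Br
Why: Grignard 1,2-addition; the weakly basic acetylide adds to the enolisable arylacetaldehyde faster than it deprotonates it. The new carbinol centre forms as a racemate and needs no control because it is oxidised in step 11.

Step 9
Reactants: 13 4-hydroxy-2H-pyran-2-one
Product: 14 2-oxo-2H-pyran-4-yl 4-methylbenzenesulfonate
Conditions: TsCl, Et3N, CH2Cl2, 0 °C
Reagents that add atoms: 4-toluenesulfonyl chloride, Cc1ccc(cc1)S(Cl)(=O)=O
Why: O-sulfonylation of the vinylogous acid turns C4 of the pyrone into an addition–elimination site.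

Step 10
Reactants: 12 rac-1-[3-(3-{2-[3-hydroxy-4,5-dimethoxyphenyl]ethyl}phenoxy)-4-methoxyphenyl]but-3-yn-2-ol, 14 2-oxo-2H-pyran-4-yl 4-methylbenzenesulfonate
Product: 15 rac-4-{5-[2-(3-{5-[2-hydroxybut-3-yn-1-yl]-2-methoxyphenoxy}phenyl)ethyl]-2,3-dimethoxyphenoxy}-2H-pyran-2-one
Conditions: K2CO3, MeCN, rt
Reagents that add atoms: none
Why: Vinylogous acyl substitution: the phenoxide adds to C4 of the pyrone to give a lactone dienolate that expels tosylate. Carbonate deprotonates only the phenol, so the propargylic hydroxyl does not compete.

Step 11
Reactants: 15 rac-4-{5-[2-(3-{5-[2-hydroxybut-3-yn-1-yl]-2-methoxyphenoxy}phenyl)ethyl]-2,3-dimethoxyphenoxy}-2H-pyran-2-one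
Product: 16 4-{2,3-dimethoxy-5-[2-(3-{2-methoxy-5-[2-oxobut-3-yn-1-yl]phenoxy}phenyl)ethyl]phenoxy}-2H-pyran-2-one
Conditions: Dess–Martin periodinane, CH2Cl2, 0 °C → rt; aq. Na2S2O3/NaHCO3 work-up
Reagents that add atoms: none
Why: Dess–Martin oxidation of a secondary propargylic alcohol under neutral, non-nucleophilic conditions, which the pyrone and the new ynone both tolerate. The carbinol stereocentre is erased; 16 is kept cold and used promptly.

Step 12
Reactants: 16 4-{2,3-dimethoxy-5-[2-(3-{2-methoxy-5-[2-oxobut-3-yn-1-yl]phenoxy}phenyl)ethyl]phenoxy}-2H-pyran-2-one
Product: 18 macrocyclic aryl ketone (tri-O-methyl ether of the target carrying C=O on the bridge carbon next to ring D), via bridged bicyclic lactone 17 (not isolated)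
Conditions: 1,2-dichlorobenzene (degassed, 0.002 M, slow addition of 16), BHT (cat.), 160 °C
Reagents that add atoms: none
Why: The 4-aryloxy-2-pyrone acts as an electron-rich diene (C3=C4–C5=C6) and the ethynyl ketone as an electron-poor dienophile in a thermal normal-demand [4+2] cycloaddition that bonds pyrone C3 to the terminal alkyne carbon and pyrone C6 to the acyl-bearing alkyne carbon, giving the 2-oxabicyclo[2.2.2]octadienone 17. A retro-[4+2] step then expels the CO–O bridge as CO2, which is irreversible and leaves ring D aromatic. The closest known reaction type is the 2-pyrone–alkyne Diels–Alder/decarboxylation route to benzenes, which has been run intramolecularly to close para-cyclophanes. Ring D closes by cycloaddition followed by cycloreversion; the 19-membered macrocycle closes end to end through the same two bonds, because diene and dienophile are the two termini of the chain. No stereocentre remains, since the two bridgehead CH centres of 17 are lost on aromatisation. The step needs para rather than meta regiochemistry, and polarity matching should secure it: pyrone C3, beta to the aryloxy oxygen and vinylogously activated by the ring oxygen, is the nucleophilic diene terminus and pairs with the electrophilic beta carbon of the ynone, which places the acyl group para to the ether oxygen. The step also needs ring closure to outrun oligomerisation, which high dilution and slow addition provide, while the long unstrained tether imposes no bias against the required orientation.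

Step 13
Reactants: 18 macrocyclic aryl ketone (tri-O-methyl ether of the target carrying C=O on the bridge carbon next to ring D)
Product: 20 tri-O-methyl ether of the target, via macrocyclic benzylic alcohol 19 (not isolated)
Conditions: Et3SiH (5 equiv.), CF3CO2H, CH2Cl2, 0 °C → rt
Reagents that add atoms: none
Why: Ionic hydrogenation: hydride transfer to the protonated ketone gives alcohol 19, which ionises to a benzylic cation stabilised by the para aryloxy group and takes a second hydride. Aryl methyl ethers and diaryl ethers are inert to silane and acid.

Step 14
Reactants: 20 tri-O-methyl ether of the target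
Product: 21 the target, the macrocyclic triphenol
Conditions: BBr3, CH2Cl2, −78 °C → rt; then H2O
Reagents that add atoms: none
Why: Lewis-acid cleavage of the three aryl methyl ethers by bromide attack at methyl on the boron-complexed oxygens; diaryl ethers are not cleaved, and the catechol is freed only in this last step.

## Compound list

1 | 3-hydroxy-4-methoxyphenylacetic acid | COc1ccc(CC(=O)O)cc1O | starting material
2 | methyl (3-hydroxy-4-methoxyphenyl)acetate | COC(=O)Cc1ccc(OC)c(O)c1 | intermediate
3 | 3-hydroxy-4,5-dimethoxybenzaldehyde | COc1cc(C=O)cc(O)c1OC | starting material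
4 | 3-(benzyloxy)-4,5-dimethoxybenzaldehyde | O=Cc1cc(OCc2ccccc2)c(OC)c(OC)c1 | intermediate
5 | 3-bromobenzyl bromide | BrCc1cccc(Br)c1 | starting material
6 | (3-bromobenzyl)triphenylphosphonium bromide | [Br-].Brc1cccc(c1)C[P+](c1ccccc1)(c1ccccc1)c1ccccc1 | intermediate
7 | 1-(benzyloxy)-5-[2-(3-bromophenyl)ethenyl]-2,3-dimethoxybenzene (E/Z mixture) | Brc1cccc(c1)C=Cc1cc(OCc2ccccc2)c(OC)c(OC)c1 | intermediate
8 | methyl [3-(3-{2-[3-(benzyloxy)-4,5-dimethoxyphenyl]ethenyl}phenoxy)-4-methoxyphenyl]acetate (E/Z mixture) | COC(=O)Cc1ccc(OC)c(c1)Oc1cccc(c1)C=Cc1cc(OC)c(OC)c(OCc2ccccc2)c1 | intermediate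
9 | methyl [3-(3-{2-[3-(benzyloxy)-4,5-dimethoxyphenyl]ethyl}phenoxy)-4-methoxyphenyl]acetate (bibenzyl benzyl ether) | COC(=O)Cc1ccc(OC)c(c1)Oc1cccc(c1)CCc1cc(OC)c(OC)c(OCc2ccccc2)c1 | intermediate
10 | methyl [3-(3-{2-[3-hydroxy-4,5-dimethoxyphenyl]ethyl}phenoxy)-4-methoxyphenyl]acetate | COC(=O)Cc1ccc(OC)c(c1)Oc1cccc(c1)CCc1cc(OC)c(OC)c(O)c1 | intermediate
11 | [3-(3-{2-[3-hydroxy-4,5-dimethoxyphenyl]ethyl}phenoxy)-4-methoxyphenyl]acetaldehyde | O=CCc1ccc(OC)c(c1)Oc1cccc(c1)CCc1cc(OC)c(OC)c(O)c1 | intermediate
12 | rac-1-[3-(3-{2-[3-hydroxy-4,5-dimethoxyphenyl]ethyl}phenoxy)-4-methoxyphenyl]but-3-yn-2-ol | C#CC(O)Cc1ccc(OC)c(c1)Oc1cccc(c1)CCc1cc(OC)c(OC)c(O)c1 | intermediate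
13 | 4-hydroxy-2H-pyran-2-one | OC1=CC(=O)OC=C1 | starting material
14 | 2-oxo-2H-pyran-4-yl 4-methylbenzenesulfonate | Cc1ccc(cc1)S(=O)(=O)OC1=CC(=O)OC=C1 | intermediate
15 | rac-4-{5-[2-(3-{5-[2-hydroxybut-3-yn-1-yl]-2-methoxyphenoxy}phenyl)ethyl]-2,3-dimethoxyphenoxy}-2H-pyran-2-one | C#CC(O)Cc1ccc(OC)c(c1)Oc1cccc(c1)CCc1cc(OC)c(OC)c(c1)OC1=CC(=O)OC=C1 | intermediate
16 | 4-{2,3-dimethoxy-5-[2-(3-{2-methoxy-5-[2-oxobut-3-yn-1-yl]phenoxy}phenyl)ethyl]phenoxy}-2H-pyran-2-one (seco pyrone ynone) | C#CC(=O)Cc1ccc(OC)c(c1)Oc1cccc(c1)CCc1cc(OC)c(OC)c(c1)OC1=CC(=O)OC=C1 | intermediate
17 | bridged bicyclic lactone: macrocyclic 2-oxabicyclo[2.2.2]octa-5,7-dien-3-one cycloadduct, pyrone C3 bonded to the former terminal alkyne carbon and pyrone C6 to the acyl-bearing carbon (racemic) | COc1ccc2cc1Oc1cccc(c1)CCc1cc(OC)c(OC)c(c1)OC1=CC3OC(=O)C1C=C3C(=O)C2 | intermediate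
18 | macrocyclic aryl ketone: tri-O-methyl ether of the target with C=O on the bridge carbon attached to ring D | COc1ccc2cc1Oc1cccc(c1)CCc1cc(OC)c(OC)c(c1)Oc1ccc(cc1)C(=O)C2 | intermediate
19 | macrocyclic benzylic alcohol: as 18 with CH(OH) in place of C=O (racemic) | COc1ccc2cc1Oc1cccc(c1)CCc1cc(OC)c(OC)c(c1)Oc1ccc(cc1)C(O)C2 | intermediate
20 | tri-O-methyl ether of the target | COc1ccc2cc1Oc1cccc(c1)CCc1cc(OC)c(OC)c(c1)Oc1ccc(cc1)CC2 | intermediate
21 | target macrocyclic triphenol (achiral) | Oc1ccc2cc1Oc1cccc(c1)CCc1cc(O)c(O)c(c1)Oc1ccc(cc1)CC2 | target

## Step count and least certain steps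

Total step count: 14. Longest linear sequence: 11 steps (from 3 through steps 2, 4, 5, 6, 7, 8, 10, 11, 12, 13 and 14).

**Step 12 (key step).**
- Risk: intermolecular cycloaddition and oligomerisation may outrun closure of the 19-membered ring, which carries a large entropic cost. The terminal ynone may degrade by enolisation or conjugate addition at the temperature the cycloaddition needs. Bonding of pyrone C6 instead of C3 to the terminal alkyne carbon would erode the para regiochemistry.
- Fallback: this forms the ring D–bridge bond by a metal-mediated macrocyclisation on a preformed ring D. It sets out from 10. The ring C phenol is arylated with 4-iodophenylboronic acid under Chan–Lam conditions (Cu(OAc)2, pyridine, air, CH2Cl2, rt) to give the 4-iodophenyl ether ester F1. Partial reduction (i-Bu2AlH, CH2Cl2, −78 °C) gives the iodo aldehyde F2. An intramolecular Nozaki–Hiyama–Kishi reaction (CrCl2, NiCl2 cat., DMF, high dilution, rt) adds the ring D carbon para to the ether oxygen to the aldehyde and closes the macrocycle as alcohol 19. This is isolated and deoxygenated with Et3SiH/CF3CO2H as in the second stage of step 13, returning to the route at 20.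

**Step 10.**
- Risk: the phenoxide may attack sulfur of the tosylate (sulfonyl transfer to the phenol) or C6 of the unsubstituted pyrone with ring opening, instead of adding at C4.
- Fallback: this uses an electrophile with no sulfonyl site. It sets out from 13, which is converted with Bu4NBr and P2O5 in toluene at 100 °C into 4-bromo-2H-pyran-2-one F3. F3 reacts with 12 and K2CO3 in MeCN by the same addition–elimination at C4 and returns to the route at 15.

**Step 11.**
- Risk: the terminal ynone may be lost during oxidation, work-up or concentration through conjugate addition of acetate or water to the unsubstituted alkyne terminus and through oligomerisation.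
- Fallback: this carries a silyl cap on the alkyne through the oxidation. It sets out from 11.
  - Addition of lithium (trimethylsilyl)acetylide (from trimethylsilylacetylene and n-BuLi, THF, −78 °C) gives the silyl-capped propargylic alcohol F4.
  - Etherification with 14 (K2CO3, MeCN, rt) gives the silyl-capped pyrone ether F5.
  - Dess–Martin oxidation gives the silyl-capped ynone F6, which should be stable to chromatography and storage.
  - Buffered desilylation (Bu4NF–AcOH, THF, −78 °C) immediately before the cycloaddition releases 16 in solution, where the route is rejoined.

**Step 7.**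
- Risk: over-reduction to the primary alcohol, and enolisation with self-aldol condensation of the arylacetaldehyde during work-up.
- Fallback: this avoids the aldehyde altogether. It sets out from 10. Aminolysis with MeNH(OMe)·HCl and i-PrMgCl (THF, −20 °C) gives the Weinreb amide F7. Ethynylmagnesium bromide (THF, 0 °C) gives the phenolic ynone F8. Luche reduction (NaBH4, CeCl3·7H2O, MeOH, −78 °C) returns to the route at 12.

**Step 13.**
- Risk: the benzylic cation may be captured by one of the electron-rich rings across the macrocycle (transannular Friedel–Crafts alkylation), or the reaction may stall at the alcohol stage.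
- Fallback: this is cation-free. It sets out from 18, which is heated with N2H4·H2O and KOH in diethylene glycol (130 °C, then 200 °C; Wolff–Kishner reduction, Huang-Minlon procedure) through the hydrazone F9 and returns to the route at 20. Any partial demethylation under these conditions is harmless, because step 14 removes all methyl ethers.

## Further compounds

F1 | step 12 | methyl [3-(3-{2-[3-(4-iodophenoxy)-4,5-dimethoxyphenyl]ethyl}phenoxy)-4-methoxyphenyl]acetate | COC(=O)Cc1ccc(OC)c(c1)Oc1cccc(c1)CCc1cc(OC)c(OC)c(c1)Oc1ccc(I)cc1
F2 | step 12 | [3-(3-{2-[3-(4-iodophenoxy)-4,5-dimethoxyphenyl]ethyl}phenoxy)-4-methoxyphenyl]acetaldehyde | O=CCc1ccc(OC)c(c1)Oc1cccc(c1)CCc1cc(OC)c(OC)c(c1)Oc1ccc(I)cc1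
F3 | step 10 | 4-bromo-2H-pyran-2-one | BrC1=CC(=O)OC=C1
F4 | step 11 | rac-1-[3-(3-{2-[3-hydroxy-4,5-dimethoxyphenyl]ethyl}phenoxy)-4-methoxyphenyl]-4-(trimethylsilyl)but-3-yn-2-ol | C[Si](C)(C)C#CC(O)Cc1ccc(OC)c(c1)Oc1cccc(c1)CCc1cc(OC)c(OC)c(O)c1
F5 | step 11 | rac-4-{5-[2-(3-{5-[2-hydroxy-4-(trimethylsilyl)but-3-yn-1-yl]-2-methoxyphenoxy}phenyl)ethyl]-2,3-dimethoxyphenoxy}-2H-pyran-2-one | C[Si](C)(C)C#CC(O)Cc1ccc(OC)c(c1)Oc1cccc(c1)CCc1cc(OC)c(OC)c(c1)OC1=CC(=O)OC=C1
F6 | step 11 | 4-{2,3-dimethoxy-5-[2-(3-{2-methoxy-5-[2-oxo-4-(trimethylsilyl)but-3-yn-1-yl]phenoxy}phenyl)ethyl]phenoxy}-2H-pyran-2-one | C[Si](C)(C)C#CC(=O)Cc1ccc(OC)c(c1)Oc1cccc(c1)CCc1cc(OC)c(OC)c(c1)OC1=CC(=O)OC=C1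
F7 | step 7 | 2-[3-(3-{2-[3-hydroxy-4,5-dimethoxyphenyl]ethyl}phenoxy)-4-methoxyphenyl]-N-methoxy-N-methylacetamide | CON(C)C(=O)Cc1ccc(OC)c(c1)Oc1cccc(c1)CCc1cc(OC)c(OC)c(O)c1
F8 | step 7 | 1-[3-(3-{2-[3-hydroxy-4,5-dimethoxyphenyl]ethyl}phenoxy)-4-methoxyphenyl]but-3-yn-2-one | C#CC(=O)Cc1ccc(OC)c(c1)Oc1cccc(c1)CCc1cc(OC)c(OC)c(O)c1
F9 | step 13 | hydrazone of macrocyclic ketone 18 | COc1ccc2cc1Oc1cccc(c1)CCc1cc(OC)c(OC)c(c1)Oc1ccc(cc1)C(=NN)C2
A1 | alternative 1 | seco bis-phenol with a 2,6-dibromophenol as ring C and a 2,6-dichlorophenol as ring D | COc1ccc(CCc2cc(Cl)c(O)c(Cl)c2)cc1Oc1cccc(CCc2cc(Br)c(O)c(Br)c2)c1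
A2 | alternative 1 | macrocyclic bromo dichloro diaryl ether | COc1ccc2cc1Oc1cccc(c1)CCc1cc(Br)c(O)c(c1)Oc1c(Cl)cc(cc1Cl)CC2
A3 | alternative 2 | seco phenol with 3-fluoro-4-nitrophenyl as ring A | [O-][N+](=O)c1ccc(CCc2ccc(Oc3cc(CCc4cccc(O)c4)cc(OC)c3OC)cc2)cc1F
A4 | alternative 2 | macrocyclic nitro diaryl ether | [O-][N+](=O)c1ccc2cc1Oc1cccc(c1)CCc1cc(OC)c(OC)c(c1)Oc1ccc(cc1)CC2
A5 | alternative 3 | 20-membered macrocyclic aryl ester (ring B benzoate of the ring A phenol) | COc1ccc2cc1OC(=O)c1cccc(c1)CCc1cc(OC)c(OC)c(c1)Oc1ccc(cc1)CC2
A6 | alternative 3 | tri-O-methyl ether of the target (same structure as 20) | COc1ccc2cc1Oc1cccc(c1)CCc1cc(OC)c(OC)c(c1)Oc1ccc(cc1)CC2
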